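All constants are those of an exercise; the result is computed.

Begin with the easy step: E.J and E.X each form from E and one partner, and the partners J and X pass into each other.

| flask | Q | E | temperature | time | remark |
|---|---|---|---|---|---|
| theta | 0.050 M | 0.0525 M (fed, over 10 min) | 60 °C | 1.0 h | the fed solution adds 0.25 times the starting volume |
| gamma | 0.050 M | 0.0525 M (fed, over 10 min) | 80 °C | 1.0 h | the fed solution adds 0.25 times the starting volume |

    E + J → E.J (k1 = 13.0 M⁻¹ min⁻¹, Ea1 = 47.0 kJ mol⁻¹)
    2 D → D2 (k2 = 0.192 M⁻¹ min⁻¹, Ea2 = 84.0 kJ mol⁻¹)
    J ⇌ X (K3 = 0.11, k3 = 1.50 min⁻¹, Ea3 = 90.0 kJ mol⁻¹, ΔH3 = −15.0 kJ mol⁻¹)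
    Q ⇌ D, rate k4*(cs4 - [D]) while solid is left; crystals form when [D] > cs4 (cs4 = 8.5 mM, k4 = 0.00268 min⁻¹)
    E + X → E.X (k5 = 11.9 M⁻¹ min⁻¹, Ea5 = 53.0 kJ mol⁻¹)
    D ⇌ J (K6 = 7.3 × 10⁻⁴, k6 = 0.0150 min⁻¹, Ea6 = 98.0 kJ mol⁻¹, ΔH6 = 12.0 kJ mol⁻¹)
    (constants at 60 °C)

1. the best flask by share of E.J in all that became E.J or E.X; "all alike" if 1.5 percentage points covers them all (theta / gamma / all alike)
2. share of E.J in all that became E.J or E.X, theta
3. share of E.J in all that became E.J or E.X, gamma

- a species is counted by the Q in it: one D2 counts as two
- where a step has two of a species, its rate is k times that concentration squared, and two are used at each turn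
- charges are per starting volume, the dose included; the dosed solution carries all of it
- given per volume of solution although it is solid: Q
- all constants are for 60 °C and move with temperature by the activation energies and enthalpies
- at the start none of Q is in solution
- what has only dissolved of Q counts as not reacted

Fix c(E) first. The feed dilutes the E charge to 0.0420 M. At its fastest, with c(D) at zero, dissolution of Q gives 1.37 mM over 1.0 h, hardly any of the E charge. So after the feed treat c(E) as constant and both trapping steps as pseudo-first-order.

Write kJ and kX for the constants of E with J and with X, kf for J → X, and K for that equilibrium. Apply the bench rule for a fast pre-equilibrium (Curtin–Hammett): let X/J stand at K, so that the share of E.J is kJ/(kJ + kX·K). For theta this gives 90.9%.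

Now solve the opposite end, where E catches X before it returns; there X/J is kf/(kX·c(E)). Join the two ends with a steady state on X: X/J = kf/(kf/K + kX·c(E)). The rule stops working where kX·c(E) reaches the return rate kf/K. In theta, 0.500 min⁻¹ stands far below 13.6 min⁻¹, a ratio of 0.0367, so theta lies near the equilibrium end. Its X/J is 0.106, and kJ/(kJ + kX·X/J) comes to 91.1%. Call that fraction the joined share.

For gamma, scale the constants: kX by 3.0, kJ by 2.61 (the logarithm of the kX factor times the ratio of the two activation energies), and kf by 6.3, with K at 0.0809. Then X/J is 0.0799 and the joined share 92.4%. The gain of 1.3 percentage points stays inside the margin of 1.5 points, so I commit to the two flasks counting as equal.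

The forecast gives all alike, with 91.1% for theta and 92.3% for gamma, on the ground that “J and X interconvert much faster than E traps them”.

The simulation reads 91.2% for theta and 92.4% for gamma, hence all alike, against joined shares of 91.1% and 92.4%. Take now the neighbour of gamma charged with 0.089 M of E, which is 1.78 equiv on Q. Its c(E) is 0.0712 M, so X/J becomes 0.0792 and the joined share 92.4%, up 0.061 points on gamma and 1.3 points on theta. That flask reads 92.4%.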